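3 questions stand on two flasks that differ in temperature.

| flask | starting material | protic impurity | free enzyme | temperature | time |
|---|---|---|---|---|---|
| Saturday's | 0.050 M | 0.0250 M | 0.01 mol% | 5 °C | 80 s |
| Friday's | 0.050 M | 0.0250 M | 0.01 mol% | 25 °C | 80 s |

- which flask leads in amount of target, in percent of the starting material charged ("all alike" within 1.5 percentage points) (Saturday's / Friday's / all alike)
- how much target is there at the end, in percent of the starting material charged: Saturday's
- how much target is there at the end, in percent of the starting material charged: Friday's

- at 25 °C the constants are as listed, elsewhere as the activation energies make them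

    free enzyme → unfolded enzyme (k1 = 1.10 × 10⁻⁴ s⁻¹, Ea1 = 186 kJ mol⁻¹)
    free enzyme → spent catalyst A (k2 = 0.0150 s⁻¹, Ea2 = 72.0 kJ mol⁻¹)
    free enzyme + target → spent catalyst B (k3 = 0.775 L mol⁻¹ s⁻¹, Ea3 = 57.0 kJ mol⁻¹)
    starting material + protic impurity → quenched substrate (k4 = 29.5 L mol⁻¹ s⁻¹, Ea4 = 48.0 kJ mol⁻¹)
    starting material + free enzyme → target + free enzyme, rate k5*[starting material]*[free enzyme]/(1 + ([starting material]/Km5)) (Km5 = 6.30 mM, k5 = 5.09 × 10⁵ L mol⁻¹ s⁻¹, Ea5 = 10.0 kJ mol⁻¹)
    (constants at 25 °C)

Starting material leaves by two roads: the enzyme step makes target, and the quench with protic impurity makes quenched substrate. The reckoning begins by freezing what barely moves, the free enzyme, at its charge E = 5.00 × 10⁻⁶ M.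

The first objection is that free enzyme dies. On Friday's flask, even with the whole charge of starting material counted as target, its half-life is

tE = 12.9 s

The half-life of starting material at the start of Friday's flask, by both roads together, is far shorter, 0.678 s. On Saturday's flask that half-life is 1.75 s, still shorter than that Friday figure, and the cold slows the step to spent catalyst A by a factor of 8.1, so this reckoning keeps E frozen in both.

Let a and h be the current starting material and impurity, P the target, L the quenched substrate and Km the constant in the rate law of the enzyme step. Then

dP/dL = Q / (h(1 + a/Km))

Here Q = k5·E/k4, which is 0.0863 M on Friday's flask, is the crossover impurity level, the impurity concentration at which the unsaturated enzyme and the quench take starting material equally fast. Q/h is the selectivity factor. Cooling slows the quench by 4.0 and the enzyme step by 1.3, so on Saturday's flask Q is 0.260 M.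

The second objection is that the enzyme starts saturated, with a/Km at 7.94 at the start. If a falls evenly as P grows from the charge A, the bracket averages

G = 1 + A/(2Km) = 4.97

Freezing h at its charge H as well gives, on Friday's flask, L = A/(1 + Q/(GH)) = 0.0295 M. That is more than the impurity charged, so this estimate fails. Letting h fall gives the better form:

G·P = Q·ln(H/(H − L)), with P + L = A

L = H(1 − exp(−G(A − L)/Q))

Trials on Friday's flask swing and close in:

L = 0.0173 M, 0.0212 M, 0.0202 M

On Saturday's flask, from the frozen start 0.0162 M:

L = 0.0119 M, 0.0129 M, 0.0127 M

This reckoning therefore commits to target of 74.6% on Saturday's flask and 59.5% on Friday's.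

The forecast named Saturday's as leader, with 75.5% (73% to 78%) against 61.5% (59% to 64.5%), each a little higher than the figure of this reckoning, holding that “the yield is set by this early split”.

In the simulation Saturday's leads, with 75.5% on Saturday's flask and 61.0% on Friday's.

On Friday's flask the quench had >99.9% of its turnover up to the asked time behind it by 8.00 s and the step to target 100% by 16.0 s. Afterwards free enzyme fell to 4.65% of its charge at 80.0 s, with starting material at 0% and target at 61.0% of the starting material charged. Friday's target, put back with Q and G, leaves impurity at exp(−GP/Q) = 17.3% of its charge, and the flask shows 21.9%. A neighbour of Friday's flask has 0.12 M of starting material and 0.208 equiv of impurity. There Q is 0.207 M and G is 10.5, and the relation gives target of 79.3%. That flask shows 79.4%.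

(The numbers of this flask come from no measurement.)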